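## Structural features

The target joins two 24-nor-friedelane (celastroid) C29 methyl esters through a 1,4-dioxane: the unprimed half gives the oxygens on aromatic C2 and C3 and keeps a C6=C7 styrene, whereas the primed half keeps a free catechol on ring A′ and offers sp3 C6′ and C7′, bonded to O3 and O2 on the α face. Each half carries seven carbocyclic stereocentres, C8 (α-H), C9 (β-Me), C13 (α-Me), C14 (β-Me), C17 (β-Me), C18 (β-H) and C20 (β-Me, α-CO2Me); C9/C8/C14/C13 and C18/C17 are contiguous and five of the seven are quaternary. C20 is remote from the rest and carries two groups of similar size, so it cannot be set by steric bias alone. Fragile groups are the catechol (oxidation, quinone/quinone methide tautomerism), the electron-rich styrene, the benzylic dioxane C–O bonds (acid) and the methyl esters (hydride, thiolate). The real difficulty is the trans-diaxial methyl array on C9, C13 and C14 next to H8, together with the isolated C20 centre. The key step exploits that this array is an oleanane array shifted by one carbon: the 10β-, 8β- and 14α-methyl groups of an olean-12-ene become 9β-, 14β- and 13α-methyl groups, and 9α-H becomes 8α-H. Ring A of the oleanane precursor is a diosphenol ether one unsaturation short of a phenol, and the C12=C13 alkene supplies that unsaturation once C10 has lost its methyl group, so that aromatisation pays for the shifts.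

## Logic of the disconnections

**35 ⇒ 33 + 34.** The O2–C7′ and O3–C6′ bonds are cut (retro hetero-Diels–Alder). Both halves then come from one monomer, because 34 is the two-electron oxidation product of 33. The forward step must add the 1,2-dione of 34 across C6′=C7′ of 33 with the right regiochemistry, on the α face, before 34 tautomerises.

**33 ⇒ 29 (through 32, 31, 30).** No skeletal bond is cut; the C6=C7 bond and the free O2–H are taken back to a saturated C6–C7 and a methyl ether. This leads to the direct product of the rearrangement. The forward demand is a benzylic dehydrogenation that spares the phenol, and a demethylation that spares styrene and esters.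

**29 ⇒ 28.** The C9–CH3, C14–CH3 and C13–CH3 bonds and the C8–H bond are cut, and CH3 is put back on C10, C8 and C14 and H on C9. Four stereocentres of the friedelane are exchanged for the array that a chair–chair–chair polyene cyclisation delivers directly. The forward step must run an oleanane-to-friedelane shift sequence against its usual equilibrium.
- The configurations encoded in 28 (4α-Me, 5α-H, 8β-Me, 9α-H, 10β-Me, 14α-Me, 17β-Me, 18β-H, 20α-CO2Me) and in 29 were compared centre by centre with both halves of 35, and all agree.
- One design point governs the route to 28: a 24-nor-3-ketone with H4 cannot be oxygenated at C2 by base and O2 without attack at tertiary C4, and its diosphenol would prefer the 3-hydroxy-3-en-2-one tautomer. The C2 oxygen and the O-methyl group are therefore installed while C4 is still quaternary (24 → 26), and C4 receives its hydrogen last (26 → 28).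

**28 ⇒ 23.** The C4–C23 bond is restored (retro-aldol in the forward sense), and O2 and its methyl group are removed. This gives a 3β-hydroxy-23-silyloxy oleanene of the type an epoxy-alcohol-derived polyene cyclisation produces.

**23 ⇒ 22.** The C4–C5, C9–C10 and C8–C14 bonds are cut (three rings, six stereocentres). The forward tricyclisation must end on the tetrasubstituted ring D alkene, attack it on the correct face and lose H12.

**22 ⇒ 14 + 20 (through 21).** The C12–C13 bond is cut. This is the convergent point: a ring D/E enol triflate and a linear epoxy tetraene. It demands a B-alkyl cross-coupling that tolerates an epoxide.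

**20 ⇒ 15 (through 19, 18, 17, 16).** C12 (olefination), the C23 oxygen (allylic oxidation) and the epoxide are removed. The forward epoxidation fixes the absolute configuration of rings A–C.

**14 ⇒ 9 (through 12, 10).** The C14=C15 bond (aldol) and C15 (one-carbon homologation) are removed, leaving a cyclohexane with three cis-disposed carbonyl groups.

**9 ⇒ 7 ⇒ 5 + 6.** C16 and C29 are rejoined as the enol ether bridge of a bicyclo[2.2.2]octene, then C17–C18 and C19–C20 are cut (retro-Diels–Alder). The bridge forces C16 and C29 onto one face, which solves the Me/CO2Me problem at C20. The endo rule relates C18 to both. One catalytic asymmetric cycloaddition must deliver C17, C18 and C20.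

**5 ⇒ 3 ⇒ 1.** Silylation and α′-methylation lead back to the commercial enone.

## Other disconnections considered

**Alternative 1:** cut C5′–C6′ of the primed ring B in the dimer.
- Forward step: acid ionises a hemiacetal carbon on O3 to an oxocarbenium ion, and the silyl-protected catechol arene closes ring B by Friedel–Crafts attack, giving A1.
- In favour: the dioxane regiochemistry (O3–C6′, O2–C7′) is fixed by connectivity. On this structural point it is better than the chosen hetero-Diels–Alder step, whose regiochemistry rests on electronic preference.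
- Against: the two halves are no longer made from one monomer. A hindered C7′–O aryl ether next to C8′ must be formed with inversion control, the catechol must be carried as silyl ethers, and the acid-labile benzylic acetal is formed under acid.
- Comparison: mechanistically a 6-endo arene closure of this kind is reliable and its C6′ configuration is controlled by the existing C7′ centre, so here it is the equal of the chosen end-game. In step economy it is worse: it adds several steps per half and loses the degeneracy that lets one monomer serve as both partners.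

**Alternative 2:** cut C13–C14 in ring C.
- Forward step: hydrogen-atom transfer from the iron hydride made from Fe(acac)3 and PhSiH3 to a C14 methylidene, then 6-exo addition of the tertiary radical to the enone β-carbon C13, giving A2.
- In favour: radical conjugate addition is very good at joining two fully substituted carbons and cannot undergo Wagner–Meerwein leakage. For the C13–C14 bond it is the equal of, or better than, any cationic method.
- Against: C8 and C9 must be set earlier on an A/B/C fragment. Ring D is still open in A2, and closing C16–C17 means making a quaternary centre at a carbon that is only β to the ketone. The C13 configuration depends on the approach of a flexible radical.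
- Comparison: structurally it builds one of the four contiguous centres per key step, where the chosen plan sets all four in one isomerisation. Mechanistically its bond-forming event is the more secure. In step economy it is linear and longer, and each half needs the full sequence.

**Alternative 3:** cut C8–C14 and C9–C10.
- Forward step: ionisation of a C14 tertiary alcohol, attack by C8 of an (E)-C8=C9 alkene, and capture of the C9 cation by the arene, giving A3.
- In favour: this type of arene-terminated cationic bicyclisation is established for the celastroid skeleton. In certainty of the skeleton-forming step it is better than the chosen plan.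
- Against: the 13α-methyl quaternary centre and the trisubstituted alkene must be built separately, and both phenol oxygens arrive as methyl ethers.
- Comparison: structurally it forms two rings and three stereocentres in one step, against four stereocentres and no ring in the chosen step. Mechanistically it is the safer of the two. In step economy it needs roughly eight more operations from 12, so it is kept as the fallback for the key step.

Key step: step 19

Assumption: the (S)-oxazaborolidine is taken to give the enantiomer of 7 drawn; if the sense proves opposite, the (R)-catalyst is used.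
Assumption: 3,4-dimethoxy-2-methylbenzaldehyde, 4-bromo-1-(trimethylsilyl)but-1-yne and (S)-3-acryloyl-4-benzyloxazolidin-2-one (fallbacks only) are taken as purchasable.

## Route

Step 1
Reactants: 1 3-methylcyclohex-2-en-1-one
Product: 3 3,6-dimethylcyclohex-2-en-1-one (racemic), via lithium dienolate 2 (not isolated)
Conditions: LiN(iPr)2, THF, −78 °C; MeI, −78 → 0 °C
Reagents that add atoms: iodomethane, CI
Why: Kinetic α′-deprotonation gives the cross-conjugated dienolate, which is C-methylated (enolate alkylation); the new centre is racemic and is flattened again in step 2.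

Step 2
Reactants: 3 3,6-dimethylcyclohex-2-en-1-one
Product: 5 2-(tert-butyldimethylsilyloxy)-1,4-dimethylcyclohexa-1,3-diene, via lithium dienolate 4 (not isolated)
Conditions: LiN(iPr)2, THF, −78 °C; TBSCl, DMPU, −78 °C → rt
Reagents that add atoms: tert-butyldimethylsilyl chloride, CC(C)(C)[Si](C)(C)Cl
Why: A second kinetic α′-deprotonation and O-silylation give the achiral 2-siloxy diene; its methyl-bearing termini are the future C17 and C20 and its oxygenated carbon is the future ester carbon C29.

Step 3
Reactants: 5 2-(tert-butyldimethylsilyloxy)-1,4-dimethylcyclohexa-1,3-diene; 6 ethyl vinyl ketone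
Product: 7 1-[5-(tert-butyldimethylsilyloxy)-1,4-dimethylbicyclo[2.2.2]oct-5-en-2-yl]propan-1-one, propanoyl endo, single enantiomer
Conditions: (S)-3,3-diphenyl-1-(o-tolyl)tetrahydropyrrolo[1,2-c][1,3,2]oxazaborole (20 mol %), AlBr3 (16 mol %), CH2Cl2, −78 → −40 °C
Reagents that add atoms: none
Why: Lewis-acid-catalysed Diels–Alder reaction: the siloxy group sends its own terminus (C20) to the CH2 of 6 and C17 to the acyl-bearing carbon, and the endo rule places the propanoyl group syn to the enol ether bridge, fixing C18 relative to C17 and C20. The chiral oxazaborolidine–AlBr3 catalyst selects the enantiomer, so all three ring E centres are set at once.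

Step 4
Reactants: 7 bicyclic silyl enol ether
Product: 9 methyl 4-formyl-1,4-dimethyl-3-propanoylcyclohexane-1-carboxylate (ester, propanoyl and formyl on one face), via aldehyde acid 8 (not isolated)
Conditions: O3, CH2Cl2, −78 °C; Me2S, −78 °C → rt; then MeOH, Me3SiCHN2, toluene, 0 °C
Reagents that add atoms: ozone, [O-][O+]=O; (trimethylsilyl)diazomethane, C[Si](C)(C)C=[N+]=[N-]
Why: Ozonolysis of the electron-rich silyl enol ether cuts the C16=C29 bridge into the C16 aldehyde on C17 and the C29 carboxyl on C20; these are cis because they come from one bridge, which fixes 20α-CO2Me/20β-Me relative to C17. Esterification with the diazoalkane is neutral and leaves the aldehyde and ketone alone.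

Step 5
Reactants: 9 keto aldehyde ester
Product: 10 methyl 4-(2-methoxyethenyl)-1,4-dimethyl-3-propanoylcyclohexane-1-carboxylate (E/Z mixture)
Conditions: Ph3P(CH2OMe)Cl, KN(SiMe3)2, THF, 0 °C; then 9, −78 °C → rt
Reagents that add atoms: (methoxymethyl)triphenylphosphonium chloride, COC[P+](c1ccccc1)(c1ccccc1)c1ccccc1.[Cl-]
Why: Wittig methoxymethylenation adds C15; at low temperature the aldehyde is olefinated faster than the hindered ethyl ketone reacts or enolises.

Step 6
Reactants: 10 enol ether
Product: 12 methyl 2,4a,7-trimethyl-1-oxo-1,4,4a,5,6,7,8,8a-octahydronaphthalene-7-carboxylate (cis-fused; 4a-Me, 8a-H and 7-Me on one face, ester on the other), via keto aldehyde 11 (not isolated)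
Conditions: 2 M HCl, THF, rt; then NaOMe, MeOH, 0 °C → rt
Reagents that add atoms: none
Why: Hydrolysis of the enol ether frees the C15 aldehyde, and intramolecular aldol condensation through C14 of the ethyl ketone closes ring D as a 2-methylcyclohexenone. The cis fusion comes from 7, since closure through the CH2 enolate is faster than enolisation at the hindered C18.

Step 7
Reactants: 12 ring D/E enone
Product: 14 methyl 2,4a,7-trimethyl-1-(trifluoromethylsulfonyloxy)-3,4,4a,5,6,7,8,8a-octahydronaphthalene-7-carboxylate, via lithium enolate 13 (not isolated)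
Conditions: LiBH(s-Bu)3, THF, −78 °C; PhNTf2, −78 → 0 °C
Reagents that add atoms: N-phenylbis(trifluoromethanesulfonimide), O=S(=O)(N(c1ccccc1)S(=O)(=O)C(F)(F)F)C(F)(F)F
Why: Conjugate hydride reduction gives the C13–C14 enolate regiospecifically without any base touching H18, and O-triflation gives the tetrasubstituted enol triflate.

Step 8
Reactants: 15 (2E,6E)-farnesol
Product: 16 (2E,6E)-farnesal
Conditions: MnO2, CH2Cl2, rt
Reagents that add atoms: none
Why: Selective oxidation of the allylic alcohol, without E/Z isomerisation under neutral conditions.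

Step 9
Reactants: 16 (2E,6E)-farnesal
Product: 17 (3E,7E)-4,8,12-trimethyltrideca-1,3,7,11-tetraene
Conditions: Ph3PCH3Br, KN(SiMe3)2, THF, 0 °C → rt
Reagents that add atoms: methyltriphenylphosphonium bromide, C[P+](c1ccccc1)(c1ccccc1)c1ccccc1.[Br-]
Why: Wittig methylenation of the enal adds C12 as the terminal carbon of a 1,3-diene.

Step 10
Reactants: 17 tetraene
Product: 18 (2E,6E,10E)-2,6,10-trimethyltrideca-2,6,10,12-tetraen-1-ol
Conditions: SeO2 (10 mol %), t-BuOOH, salicylic acid (10 mol %), CH2Cl2, rt
Reagents that add atoms: tert-butyl hydroperoxide, CC(C)(C)OO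
Why: Selenium dioxide allylic oxidation (ene reaction, then 2,3-sigmatropic shift) takes the (E)-methyl group of the terminal, most electron-rich trisubstituted alkene and gives the (E)-allylic alcohol.

Step 11
Reactants: 18 tetraenol
Product: 19 [(2S,3S)-3-[(3E,7E)-3,7-dimethyldeca-3,7,9-trien-1-yl]-2-methyloxiran-2-yl]methanol
Conditions: Ti(OiPr)4 (10 mol %), L-(+)-diethyl tartrate (12 mol %), t-BuOOH, 4 Å MS, CH2Cl2, −20 °C
Reagents that add atoms: tert-butyl hydroperoxide, CC(C)(C)OO
Why: Sharpless asymmetric epoxidation acts only on the allylic alcohol; the L-(+)-tartrate complex should deliver the (2S,3S)-epoxide, i.e. the 3S centre that becomes the 3β-oxygen and fixes the absolute sense of rings A–C.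

Step 12
Reactants: 19 epoxy alcohol
Product: 20 tert-butyldimethylsilyl ether of 19
Conditions: TBSCl, imidazole, DMF, 0 °C → rt
Reagents that add atoms: tert-butyldimethylsilyl chloride, CC(C)(C)[Si](C)(C)Cl
Why: Silylation of the primary alcohol, so that the Lewis acid of step 14 meets an ether and not a free hydroxyl.

Step 13
Reactants: 20 silyl epoxy tetraene; 14 enol triflate
Product: 22 methyl 2,4a,7-trimethyl-1-[(3E,7E)-4,8-dimethyl-10-[(2S,3S)-3-(tert-butyldimethylsilyloxymethyl)-3-methyloxiran-2-yl]deca-3,7-dien-1-yl]-3,4,4a,5,6,7,8,8a-octahydronaphthalene-7-carboxylate, via B-alkyl-9-BBN adduct 21 (not isolated)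
Conditions: 9-BBN-H, THF, 0 °C → rt; then 14, PdCl2(dppf) (5 mol %), AsPh3, Cs2CO3, DMF/H2O, rt
Reagents that add atoms: none
Why: 9-BBN-H hydroborates only the terminal vinyl group (boron on C12), and B-alkyl Suzuki–Miyaura coupling with 14 forms C12–C13 and the tetrasubstituted C13=C14 alkene. Epoxide, ester and silyl ether are inert to both reagents.

Step 14
Reactants: 22 epoxy polyene
Product: 23 methyl 23-(tert-butyldimethylsilyloxy)-3β-hydroxyolean-12-en-29-oate
Conditions: MeAlCl2, CH2Cl2, −78 °C; aqueous work-up
Reagents that add atoms: none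
Why: Epoxide-initiated cation–olefin tricyclisation through chair–chair–chair folding: anti opening at C4 and anti addition across the two (E)-alkenes set C3, C4, C5, C10, C9 and C8. The ring D alkene is attacked at C14 on the face opposite the pseudoaxial C18–C19 bond (14α-Me), and the C13 cation loses the axial H12.

Step 15
Reactants: 23 3β-alcohol
Product: 24 methyl 23-(tert-butyldimethylsilyloxy)-3-oxoolean-12-en-29-oate
Conditions: Dess–Martin periodinane, CH2Cl2, rt
Reagents that add atoms: none
Why: Dess–Martin oxidation of the hindered secondary alcohol; silyl ether, ester and 12-ene are untouched.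

Step 16
Reactants: 24 3-ketone
Product: 25 methyl 23-(tert-butyldimethylsilyloxy)-2-hydroxy-3-oxooleana-1,12-dien-29-oate
Conditions: KOt-Bu, O2 (1 atm), t-BuOH, rt; dilute HCl work-up
Reagents that add atoms: dioxygen, O=O
Why: Base-mediated autoxidation of the ketone enolate; with C4 still quaternary only C2 can be oxygenated, so the 2-hydroxy-1-en-3-one (diosphenol) should form as one regioisomer.

Step 17
Reactants: 25 diosphenol
Product: 26 methyl 23-(tert-butyldimethylsilyloxy)-2-methoxy-3-oxooleana-1,12-dien-29-oate
Conditions: MeI, K2CO3, acetone, 50 °C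
Reagents that add atoms: iodomethane, CI
Why: O-Alkylation of the diosphenol locks the enol ether on O2 with the double bond at C1=C2, conjugated to C10, before C4 can enolise.

Step 18
Reactants: 26 diosphenol methyl ether
Product: 28 methyl 2-methoxy-3-oxo-24-noroleana-1,12-dien-29-oate (4α-methyl), via 23-hydroxy ketone 27 (not isolated)
Conditions: Bu4NF, THF, 0 °C → rt; then K2CO3, MeOH, 40 °C
Reagents that add atoms: none
Why: Fluoride frees the hydroxymethyl group β to the ketone, and base-induced retro-aldol loss of formaldehyde removes that carbon. Protonation of the enolate under equilibrating conditions leaves the equatorial 4α-methyl group.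

Step 19
Reactants: 28 methyl 2-methoxy-3-oxo-24-noroleana-1,12-dien-29-oate
Product: 29 methyl 3-hydroxy-2-methoxy-24-norfriedela-1,3,5(10)-trien-29-oate (8α-H, 9β-Me, 13α-Me, 14β-Me)
Conditions: Tf2NH (0.3 equiv), (CF3)2CHOH/CH2Cl2 (1:3), −20 °C → rt
Reagents that add atoms: none
Why: Proposed new method: protonation of C12 gives the C13 cation, and four suprafacial 1,2-shifts follow, each migrating group axial and antiperiplanar to the one before in the all-chair skeleton: 14α-CH3 to C13, 8β-CH3 to C14, 9α-H to C8 and 10β-CH3 to C9. The resulting C10 cation is an allyl cation over C10–C1–C2 whose C2 terminus carries the methoxy group; loss of H5 gives a 2,4-dienone and enolisation through H4 gives the phenol, which drains the otherwise unfavourable equilibrium irreversibly. The closest known reactions are the acid-induced friedelene-to-oleanene backbone rearrangement, which passes through the same cations in the opposite sense, and the dienone–phenol rearrangement, in which aromatisation pays for a 1,2-shift. The step closes no ring. C13, C14, C8 and C9 are each set by retention of face of the migrating group, i.e. by C14, C8, C9 and C10 of 28; C17, C18 and C20 are not touched. The selectivity needed is that proton loss from the C14, C8 and C9 cations stays reversible and that the C13 cation does not lose H18. A strong acid with a non-basic counter-ion in an ionising solvent should secure the first; the cis D/E fusion, in which H18 is equatorial to ring D and poorly aligned with the empty orbital, together with low temperature, should secure the second. Protonation of the enone oxygen or of C1 is reversible and unproductive.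

Step 20
Reactants: 29 monomer 2-O-methyl ether
Product: 30 methyl 3-acetoxy-2-methoxy-24-norfriedela-1,3,5(10)-trien-29-oate
Conditions: Ac2O, pyridine, DMAP (cat.), CH2Cl2, rt
Reagents that add atoms: acetic anhydride, CC(=O)OC(C)=O
Why: Acetylation masks the phenol so that the quinone oxidant of step 21 cannot oxidise it.

Step 21
Reactants: 30 aryl acetate
Product: 31 methyl 3-acetoxy-2-methoxy-24-norfriedela-1,3,5(10),6-tetraen-29-oate
Conditions: DDQ (1.2 equiv), 1,4-dioxane, 80 °C
Reagents that add atoms: none
Why: DDQ dehydrogenation: hydride abstraction from benzylic C6, para to the methoxy group, then loss of H7, gives the C6=C7 styrene; C8 keeps its α-hydrogen.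

Step 22
Reactants: 31 styrene acetate
Product: 32 methyl 3-hydroxy-2-methoxy-24-norfriedela-1,3,5(10),6-tetraen-29-oate
Conditions: K2CO3, MeOH, rt
Reagents that add atoms: none
Why: Methanolysis removes the aryl acetate; the tertiary methyl ester cannot change under methoxide.

Step 23
Reactants: 32 2-methoxyphenol
Product: 33 methyl 2,3-dihydroxy-24-norfriedela-1,3,5(10),6-tetraen-29-oate
Conditions: BCl3 (2.5 equiv), Bu4NI (2.5 equiv), CH2Cl2, −78 → 0 °C; then ice-water
Reagents that add atoms: none
Why: Lewis-acid-assisted aryl methyl ether cleavage: the free 3-hydroxyl binds boron, the neighbouring 2-methoxy oxygen is activated within the resulting chelate, and iodide removes its methyl group by SN2 attack. At −78 to 0 °C the hindered tertiary methyl ester and the conjugated C6=C7 bond should survive, as esters and stilbene-type alkenes do with this reagent pair.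

Step 24
Reactants: 33 catechol monomer (two molecules)
Product: 35 CNP0224843.1 (target dimer), via ortho-quinone 34 (not isolated)
Conditions: Ag2O (0.55 equiv), 4 Å MS, CH2Cl2, rt, dark
Reagents that add atoms: none
Why: Half an equivalent of oxidant converts part of 33 into 34 (redox exchange between the two is degenerate), and inverse-electron-demand hetero-Diels–Alder addition of the 1,2-dione to the electron-rich C6′=C7′ bond of 33 closes the dioxane. C7′ should bond first to O2 and the benzylic C6′ then to O3; attack on the α face, away from the 9β- and 14β-methyl groups, sets C6′ and C7′.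

## Compound list

1 | 3-methylcyclohex-2-en-1-one | CC1=CC(=O)CCC1 | starting material
2 | lithium dienolate of 1 (cross-conjugated) | [Li]OC1=CCCC(C)=C1 | intermediate
3 | 3,6-dimethylcyclohex-2-en-1-one (racemic) | CC1CCC(C)=CC1=O | intermediate
4 | lithium dienolate of 3 (cross-conjugated) | [Li]OC1=C(C)CCC(C)=C1 | intermediate
5 | 2-(tert-butyldimethylsilyloxy)-1,4-dimethylcyclohexa-1,3-diene | CC1=CC(O[Si](C)(C)C(C)(C)C)=C(C)CC1 | intermediate
6 | ethyl vinyl ketone (pent-1-en-3-one) | CCC(=O)C=C | starting material
7 | 1-[5-(tert-butyldimethylsilyloxy)-1,4-dimethylbicyclo[2.2.2]oct-5-en-2-yl]propan-1-one, endo-propanoyl; bridgehead next to the acyl carbon is the future C17 | CCC(=O)[C@@H]1C[C@@]2(C)CC[C@]1(C)C=C2O[Si](C)(C)C(C)(C)C | intermediate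
8 | 4-formyl-1,4-dimethyl-3-propanoylcyclohexane-1-carboxylic acid (carboxyl, propanoyl and formyl cis) | OC(=O)[C@]1(C)CC[C@](C)(C=O)[C@@H](C1)C(=O)CC | intermediate
9 | methyl 4-formyl-1,4-dimethyl-3-propanoylcyclohexane-1-carboxylate (ester, propanoyl and formyl cis) | COC(=O)[C@]1(C)CC[C@](C)(C=O)[C@@H](C1)C(=O)CC | intermediate
10 | methyl 4-(2-methoxyethenyl)-1,4-dimethyl-3-propanoylcyclohexane-1-carboxylate (E/Z) | COC(=O)[C@]1(C)CC[C@](C)(C=COC)[C@@H](C1)C(=O)CC | intermediate
11 | methyl 1,4-dimethyl-4-(2-oxoethyl)-3-propanoylcyclohexane-1-carboxylate | COC(=O)[C@]1(C)CC[C@](C)(CC=O)[C@@H](C1)C(=O)CC | intermediate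
12 | methyl 2,4a,7-trimethyl-1-oxo-1,4,4a,5,6,7,8,8a-octahydronaphthalene-7-carboxylate, cis-fused (ring D/E enone; 17β-Me, 18β-H, 20β-Me, 20α-CO2Me) | COC(=O)[C@]1(C)CC[C@]2(C)CC=C(C)C(=O)[C@@H]2C1 | intermediate
13 | lithium enolate from conjugate reduction of 12 | COC(=O)[C@]1(C)CC[C@]2(C)CCC(C)=C(O[Li])[C@@H]2C1 | intermediate
14 | methyl 2,4a,7-trimethyl-1-(trifluoromethylsulfonyloxy)-3,4,4a,5,6,7,8,8a-octahydronaphthalene-7-carboxylate, cis-fused | COC(=O)[C@]1(C)CC[C@]2(C)CCC(C)=C(OS(=O)(=O)C(F)(F)F)[C@@H]2C1 | intermediate
15 | (2E,6E)-farnesol | CC(C)=CCC/C(C)=C/CC/C(C)=C/CO | starting material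
16 | (2E,6E)-farnesal | CC(C)=CCC/C(C)=C/CC/C(C)=C/C=O | intermediate
17 | (3E,7E)-4,8,12-trimethyltrideca-1,3,7,11-tetraene | CC(C)=CCC/C(C)=C/CC/C(C)=C/C=C | intermediate
18 | (2E,6E,10E)-2,6,10-trimethyltrideca-2,6,10,12-tetraen-1-ol | OC/C(C)=C/CC/C(C)=C/CC/C(C)=C/C=C | intermediate
19 | [(2S,3S)-3-[(3E,7E)-3,7-dimethyldeca-3,7,9-trien-1-yl]-2-methyloxiran-2-yl]methanol | OC[C@]1(C)O[C@H]1CC/C(C)=C/CC/C(C)=C/C=C | intermediate
20 | tert-butyldimethylsilyl ether of 19 | CC(C)(C)[Si](C)(C)OC[C@]1(C)O[C@H]1CC/C(C)=C/CC/C(C)=C/C=C | intermediate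
21 | B-alkyl-9-BBN adduct of 20 (boron on C12) | CC(C)(C)[Si](C)(C)OC[C@]1(C)O[C@H]1CC/C(C)=C/CC/C(C)=C/CCB1C2CCCC1CCC2 | intermediate
22 | coupled epoxy polyene (ring D/E unit joined at C13 to the C12 chain; (2S,3S)-epoxide, two (E)-alkenes) | COC(=O)[C@]1(C)CC[C@]2(C)CCC(C)=C(CC/C=C(C)/CC/C=C(C)/CC[C@@H]3O[C@@]3(C)CO[Si](C)(C)C(C)(C)C)[C@@H]2C1 | intermediate
23 | methyl 23-(tert-butyldimethylsilyloxy)-3β-hydroxyolean-12-en-29-oate | COC(=O)[C@]1(C)CC[C@]2(C)CC[C@]3(C)C(=CC[C@H]4[C@@]3(C)CC[C@H]5[C@](C)(CO[Si](C)(C)C(C)(C)C)[C@@H](O)CC[C@]45C)[C@@H]2C1 | intermediate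
24 | methyl 23-(tert-butyldimethylsilyloxy)-3-oxoolean-12-en-29-oate | COC(=O)[C@]1(C)CC[C@]2(C)CC[C@]3(C)C(=CC[C@H]4[C@@]3(C)CC[C@H]5[C@](C)(CO[Si](C)(C)C(C)(C)C)C(=O)CC[C@]45C)[C@@H]2C1 | intermediate
25 | methyl 23-(tert-butyldimethylsilyloxy)-2-hydroxy-3-oxooleana-1,12-dien-29-oate | COC(=O)[C@]1(C)CC[C@]2(C)CC[C@]3(C)C(=CC[C@H]4[C@@]3(C)CC[C@H]5[C@](C)(CO[Si](C)(C)C(C)(C)C)C(=O)C(O)=C[C@]45C)[C@@H]2C1 | intermediate
26 | methyl 23-(tert-butyldimethylsilyloxy)-2-methoxy-3-oxooleana-1,12-dien-29-oate | COC(=O)[C@]1(C)CC[C@]2(C)CC[C@]3(C)C(=CC[C@H]4[C@@]3(C)CC[C@H]5[C@](C)(CO[Si](C)(C)C(C)(C)C)C(=O)C(OC)=C[C@]45C)[C@@H]2C1 | intermediate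
27 | methyl 23-hydroxy-2-methoxy-3-oxooleana-1,12-dien-29-oate | COC(=O)[C@]1(C)CC[C@]2(C)CC[C@]3(C)C(=CC[C@H]4[C@@]3(C)CC[C@H]5[C@](C)(CO)C(=O)C(OC)=C[C@]45C)[C@@H]2C1 | intermediate
28 | methyl 2-methoxy-3-oxo-24-noroleana-1,12-dien-29-oate (4α-Me) | COC(=O)[C@]1(C)CC[C@]2(C)CC[C@]3(C)C(=CC[C@H]4[C@@]3(C)CC[C@H]5[C@H](C)C(=O)C(OC)=C[C@]45C)[C@@H]2C1 | intermediate
29 | methyl 3-hydroxy-2-methoxy-24-norfriedela-1,3,5(10)-trien-29-oate (6,7-dihydro monomer 2-O-methyl ether) | COC(=O)[C@]1(C)CC[C@]2(C)CC[C@]3(C)[C@H]4CCc5c(cc(OC)c(O)c5C)[C@]4(C)CC[C@@]3(C)[C@@H]2C1 | intermediate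
30 | methyl 3-acetoxy-2-methoxy-24-norfriedela-1,3,5(10)-trien-29-oate | COC(=O)[C@]1(C)CC[C@]2(C)CC[C@]3(C)[C@H]4CCc5c(cc(OC)c(OC(C)=O)c5C)[C@]4(C)CC[C@@]3(C)[C@@H]2C1 | intermediate
31 | methyl 3-acetoxy-2-methoxy-24-norfriedela-1,3,5(10),6-tetraen-29-oate | COC(=O)[C@]1(C)CC[C@]2(C)CC[C@]3(C)[C@H]4C=Cc5c(cc(OC)c(OC(C)=O)c5C)[C@]4(C)CC[C@@]3(C)[C@@H]2C1 | intermediate
32 | methyl 3-hydroxy-2-methoxy-24-norfriedela-1,3,5(10),6-tetraen-29-oate | COC(=O)[C@]1(C)CC[C@]2(C)CC[C@]3(C)[C@H]4C=Cc5c(cc(OC)c(O)c5C)[C@]4(C)CC[C@@]3(C)[C@@H]2C1 | intermediate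
33 | methyl 2,3-dihydroxy-24-norfriedela-1,3,5(10),6-tetraen-29-oate (catechol monomer) | COC(=O)[C@]1(C)CC[C@]2(C)CC[C@]3(C)[C@H]4C=Cc5c(cc(O)c(O)c5C)[C@]4(C)CC[C@@]3(C)[C@@H]2C1 | intermediate
34 | methyl 2,3-dioxo-24-norfriedela-1(10),4,6-trien-29-oate (ortho-quinone) | COC(=O)[C@]1(C)CC[C@]2(C)CC[C@]3(C)[C@H]4C=CC5=C(C)C(=O)C(=O)C=C5[C@]4(C)CC[C@@]3(C)[C@@H]2C1 | intermediate
35 | CNP0224843.1 (dimer; O3–C6′ and O2–C7′ dioxane, both oxygens α on the primed half) | COC(=O)[C@]1(C)CC[C@]2(C)CC[C@]3(C)[C@H]4C=Cc5c(cc6c(c5C)O[C@@H]5c7c(cc(O)c(O)c7C)[C@]7(C)CC[C@@]8(C)[C@@H]9C[C@](C)(C(=O)OC)CC[C@]9(C)CC[C@]8(C)[C@H]7[C@@H]5O6)[C@]4(C)CC[C@@]3(C)[C@@H]2C1 | target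

## Step count and least certain steps

Total: 24 steps. Longest linear sequence: 19 steps (steps 1–7, 13–24); the chain branch (steps 8–12) has 5 steps.

**Step 19 (key step).**
- What may go wrong: the cationic sequence may stall. Proton loss from the C14, C8 or C9 cations could drain material into 14-ene, 7-ene or 9(11)-ene isomers that fall back to oleanenes, because the cation equilibrium favours the oleanane side until C10 is reached. Deprotonation of the C13 cation towards the 13(18)-ene, followed by reprotonation, would erode C18.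
- Fallback (known chemistry, from 12 back to 29): MeLi/CeCl3 adds to 12 to give the tertiary allylic alcohol F1. Oxidative 1,3-transposition with pyridinium chlorochromate, C5H5NH[CrO3Cl], gives the β-methyl enone F2. Copper-mediated conjugate addition of 4-(trimethylsilyl)but-3-ynylmagnesium bromide (CuBr·SMe2, Me3SiCl) from the β face, then MeLi and PhNTf2, gives the enol triflate F3, in which C13 carries its α-methyl group. Pd(OAc)2/PPh3 with HCO2H/Et3N reduces F3 to the 14-ene F4. K2CO3/MeOH gives the terminal alkyne F5. Zirconium-catalysed carboalumination (AlMe3, Cp2ZrCl2) and iodination give the (E)-vinyl iodide F6. 3,4-Dimethoxy-2-methylstyrene F7 (from the commercial aldehyde by Wittig methylenation) is hydroborated to its 9-BBN adduct F8 and coupled with F6 (PdCl2(dppf), Cs2CO3) to the aryl diene F9. MeSO3H in CH2Cl2 at low temperature protonates C15 of the 14-ene, and the C14 cation sets off the arene-terminated cationic bicyclisation to the dimethyl ether F10 (the same compound as A3). BCl3 at low temperature cleaves the methoxy group on C3, which is flanked on both sides, twisted out of the ring plane and therefore the more Lewis-basic, and gives 29.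

**Step 14.**
- What may go wrong: premature termination after one or two rings, because C8–C14 bond formation joins two fully substituted carbons; attack on the wrong face of the ring D alkene; and proton loss from C13 towards C18 instead of C12.
- Fallback (stepwise ring C closure, from 20 and 14 back to 23): MeAlCl2 bicyclisation of 20 alone, ending by loss of H9, gives the A/B bicycle F11 with a C8=C9 bond conjugated to the vinyl group. 9-BBN-H gives the adduct F12, and Suzuki–Miyaura coupling with 14 gives the seco-C compound F13. SnCl4 or TfOH then protonates C9 from the α face, C14 attacks the C8 cation and loss of H12 gives 23, as in acid cyclisations of onoceradiene-type seco-triterpenes.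

**Step 3.**
- What may go wrong: slow turnover with a diene substituted at both termini, a stepwise Mukaiyama–Michael pathway that stops before the second bond forms, or insufficient enantio- or endo-selectivity.
- Fallback (auxiliary control, from 5 back to 7): Et2AlCl-promoted Diels–Alder reaction of 5 with (S)-3-acryloyl-4-benzyloxazolidin-2-one gives the endo imide F14 (the (R)-auxiliary if the sense is opposite). Me(MeO)NH·HCl/AlMe3 gives the Weinreb amide F15, and EtMgBr gives 7.

**Step 24.**
- What may go wrong: tautomerisation of 34 to the hydroxy quinone methide before cycloaddition, addition with the opposite orientation of O2 and O3, or oligomerisation of the catechol.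
- Fallback (cross-cycloaddition of two differentiated monomers, from 33 and 32 back to 35): 33 is silylated (TBSCl, imidazole) to the bis-silyl ether F16. Separately, 32 is oxidised with IBX to 34, which is combined at once with F16 to give the dimer bis-silyl ether F17 (the same compound as A1). Bu4NF buffered with AcOH gives 35.

**Step 23.**
- What may go wrong: hydrogen chloride released when the phenol binds boron may add to the electron-rich C6=C7 bond or start its cationic dimerisation, and prolonged exposure to the Lewis acid may begin to cleave the methyl ester.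
- Fallback (oxidative dealkylation in place of Lewis-acid cleavage, from 32 back to 33): IBX in DMF at 0 °C oxygenates the methoxy-bearing ortho carbon of the phenol and expels methanol to give the ortho-quinone 34, and aqueous Na2S2O4 added to the same flask reduces it at once to 33, so that no acid meets the styrene; no new compound.

## Further compounds

F1 | step 19 | tertiary allylic alcohol from 12 and MeLi (C13 carbinol, configuration at C13 immaterial) | COC(=O)[C@]1(C)CC[C@]2(C)CC=C(C)C(C)(O)[C@@H]2C1
F2 | step 19 | transposed enone (C15 ketone, C13(Me)=C14(Me)), cis-fused | COC(=O)[C@]1(C)CC[C@]2(C)CC(=O)C(C)=C(C)[C@@H]2C1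
F3 | step 19 | enol triflate with 13α-methyl and 13β-[4-(trimethylsilyl)but-3-ynyl] | COC(=O)[C@]1(C)CC[C@]2(C)CC(OS(=O)(=O)C(F)(F)F)=C(C)[C@@](C)(CCC#C[Si](C)(C)C)[C@@H]2C1
F4 | step 19 | 14-ene after triflate reduction (silyl alkyne) | COC(=O)[C@]1(C)CC[C@]2(C)CC=C(C)[C@@](C)(CCC#C[Si](C)(C)C)[C@@H]2C1
F5 | step 19 | terminal alkyne | COC(=O)[C@]1(C)CC[C@]2(C)CC=C(C)[C@@](C)(CCC#C)[C@@H]2C1
F6 | step 19 | (E)-vinyl iodide (C9 methyl, C8 iodide) | COC(=O)[C@]1(C)CC[C@]2(C)CC=C(C)[C@@](C)(CC/C(C)=C/I)[C@@H]2C1
F7 | step 19 | 3,4-dimethoxy-2-methylstyrene | C=Cc1ccc(OC)c(OC)c1C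
F8 | step 19 | 9-BBN adduct of F7 | COc1ccc(CCB2C3CCCC2CCC3)c(C)c1OC
F9 | step 19 | aryl diene, substrate of the arene-terminated bicyclisation ((E)-C8=C9) | COC(=O)[C@]1(C)CC[C@]2(C)CC=C(C)[C@@](C)(CC/C(C)=C/CCc3ccc(OC)c(OC)c3C)[C@@H]2C1
F10 | step 19 | methyl 2,3-dimethoxy-24-norfriedela-1,3,5(10)-trien-29-oate | COC(=O)[C@]1(C)CC[C@]2(C)CC[C@]3(C)[C@H]4CCc5c(cc(OC)c(OC)c5C)[C@]4(C)CC[C@@]3(C)[C@@H]2C1
F11 | step 14 | A/B bicycle from 20 (3β-OH, 23-silyloxy, C8=C9, 9-vinyl) | C=CC1=C(C)CC[C@H]2[C@](C)(CO[Si](C)(C)C(C)(C)C)[C@@H](O)CC[C@]12C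
F12 | step 14 | 9-BBN adduct of F11 (boron on C12) | B1(CCC2=C(C)CC[C@H]3[C@](C)(CO[Si](C)(C)C(C)(C)C)[C@@H](O)CC[C@]23C)C2CCCC1CCC2
F13 | step 14 | seco-C compound (A/B bicycle joined through C11–C12 to the ring D/E unit) | COC(=O)[C@]1(C)CC[C@]2(C)CCC(C)=C(CCC3=C(C)CC[C@H]4[C@](C)(CO[Si](C)(C)C(C)(C)C)[C@@H](O)CC[C@]34C)[C@@H]2C1
F14 | step 3 | endo Diels–Alder imide of 5 with (S)-3-acryloyl-4-benzyloxazolidin-2-one | O=C([C@@H]1C[C@@]2(C)CC[C@]1(C)C=C2O[Si](C)(C)C(C)(C)C)N1C(=O)OC[C@@H]1Cc1ccccc1
F15 | step 3 | Weinreb amide from F14 | CON(C)C(=O)[C@@H]1C[C@@]2(C)CC[C@]1(C)C=C2O[Si](C)(C)C(C)(C)C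
F16 | step 24 | bis(tert-butyldimethylsilyl) ether of 33 | COC(=O)[C@]1(C)CC[C@]2(C)CC[C@]3(C)[C@H]4C=Cc5c(cc(O[Si](C)(C)C(C)(C)C)c(O[Si](C)(C)C(C)(C)C)c5C)[C@]4(C)CC[C@@]3(C)[C@@H]2C1
F17 | step 24 | target bis(tert-butyldimethylsilyl) ether | COC(=O)[C@]1(C)CC[C@]2(C)CC[C@]3(C)[C@H]4C=Cc5c(cc6c(c5C)O[C@@H]5c7c(cc(O[Si](C)(C)C(C)(C)C)c(O[Si](C)(C)C(C)(C)C)c7C)[C@]7(C)CC[C@@]8(C)[C@@H]9C[C@](C)(C(=O)OC)CC[C@]9(C)CC[C@]8(C)[C@H]7[C@@H]5O6)[C@]4(C)CC[C@@]3(C)[C@@H]2C1
F0 | step 23 | none | none
A1 | alternative 1 | target bis(tert-butyldimethylsilyl) ether | COC(=O)[C@]1(C)CC[C@]2(C)CC[C@]3(C)[C@H]4C=Cc5c(cc6c(c5C)O[C@@H]5c7c(cc(O[Si](C)(C)C(C)(C)C)c(O[Si](C)(C)C(C)(C)C)c7C)[C@]7(C)CC[C@@]8(C)[C@@H]9C[C@](C)(C(=O)OC)CC[C@]9(C)CC[C@]8(C)[C@H]7[C@@H]5O6)[C@]4(C)CC[C@@]3(C)[C@@H]2C1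
A2 | alternative 2 | A/B/C tricycle with ring E ketone on C13 and a C14 silyloxyethyl chain | COC(=O)[C@]1(C)CC[C@@H](C)[C@@H](C1=O)[C@]2(C)CC[C@@]3(C)c4cc(OC)c(OC)c(C)c4CC[C@@H]3[C@@]2(C)CCO[Si](C)(C)C(C)(C)C
A3 | alternative 3 | methyl 2,3-dimethoxy-24-norfriedela-1,3,5(10)-trien-29-oate | COC(=O)[C@]1(C)CC[C@]2(C)CC[C@]3(C)[C@H]4CCc5c(cc(OC)c(OC)c5C)[C@]4(C)CC[C@@]3(C)[C@@H]2C1
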